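The runs are simulated with made-up constants; noise was put on by code.

Start at the early readings: mono adduct plus substrate already falls short of the charge, in ochre by 4 percentage points at 1.33 h. Call this gap the shortfall. Substrate is the limiting reagent here: at 8.00 h it reads 0.6% in ochre and 1.1% in red, so count partner above 1 equivalent as excess.

| setting | violet | red | ochre | cedar | maple | oak |
|---|---|---|---|---|---|---|
| substrate | 0.30 M | 0.30 M | 0.30 M | 0.30 M | 0.30 M | 0.30 M |
| coupling partner | 1.1 equiv | 1.9 equiv | 2.6 equiv | 1.20 equiv | 2.50 equiv | 3.00 equiv |
| remark | run made earlier | run made earlier | run made earlier |  |  |  |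
| time |  |  |  | 10 h | 10 h | 10 h |

- violet (time / h: mono adduct / %, substrate / %): 0.500: 29.7, 69.9; 1.00: 45.0, 53.6; 2.00: 62.1, 35.8; 4.00: 76.0, 20.5; 8.00: 85.8, 9.8
- red (time / h: mono adduct / %, substrate / %): 0.667: 53.9, 44.3; 2.00: 81.4, 14.3; 3.00: 88.0, 7.0; 5.00: 91.9, 2.1; 8.00: 92.6, 1.1
- ochre (time / h: mono adduct / %, substrate / %): 1.33: 82.1, 13.9; 3.00: 90.3, 1.5; 4.00: 91.1, 0.7; 6.00: 89.2, 0.1; 8.00: 88.3, 0.6

(readings scatter by 0.5 percentage points)

- a reading or a percentage of mono adduct counts all its forms, free or not

1. amount of mono adduct at the end, in percent of the substrate charged, for each flask in turn (cedar, maple, oak)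

Now bracket maple, taking its substrate as spent by 10 h, as ochre's readings suggest. At 8.00 h ochre's shortfall of 11.1% per excess equivalent is 6.94%, and red's is 7.00%. If the shortfall stopped there, maple would keep 89.6%: that is the upper bound.

For the lower bound, replace the curve by its mean. Define the mean leak, the shortfall per excess equivalent per hour averaged from zero to 8.00 h: 0.00867 /h. Run straight on to 10 h, it leaves maple 87.0%.

Tighten the top. Ochre's late slope from 3.00 h to 8.00 h reads 0.00363 /h per excess equivalent, lower than the mean leak but not zero. Two more hours at that slope bring the upper bound to 88.5%, though this slope carries much of the readings' scatter.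

The forecast gives 90%, 89.2% and 86.3%, holding that “The second step therefore seems to die with time”. Its maple value lies inside the first bracket and above the tightened top.

The flasks give 91.0%, 86.8% and 83.2% for cedar, maple and oak, which is within the forecast's margin.

    crystals ⇌ mono adduct, rate k1*(cs1 - [mono adduct]) while solid is left; crystals form when [mono adduct] > cs1 (solubility = 4.50 mM, k = 0.250 /min)
    coupling partner + mono adduct → double product (k = 0.0220 /M/min)
    substrate + coupling partner → mono adduct (k = 0.0430 /M/min)

Maple stands at 86.8%, which is 0.20 points under the 87.0% of the mean-leak line. Carried to oak, the mean leak gives 82.7%, and oak stands at 83.2%. Maple still holds 86.8% because of two things acting together: the ceiling that the crystals put on dissolved mono adduct, and the hour of the reading, against one ten times later. Without that ceiling maple holds 6.05% at 10 h, and with it, read at 100 h, maple holds 31.3%.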